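Numbering follows the elemane skeleton (ring C5–C10; lactone O–C6–C7–C11–C12; C13 exocyclic methylene). Everything rests on cutting C6–C7, the bond shared by the cyclohexane and the α-methylene-γ-lactone: C6–O/C7–C11(=C13)–C12 is the retron of a carbonyl 2-(alkoxycarbonyl)allylation. A chromium-mediated intramolecular Nozaki–Hiyama–Kishi-type allylation of a lactol-masked C6 aldehyde by a C7=C11 2-(bromomethyl)enoate closes the carbocycle, sets C6 and C7, creates the exocyclic methylene and lactonises in one operation. The open-chain precursor carries C5, C8 and C10, set from an (S)-glutamate-derived lactone by an Ireland–Claisen rearrangement; the acrylate arrives by a Morita–Baylis–Hillman reaction.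

Key step: step 19

Remark: further locants are C1=C2 (vinyl on C10), C14 (CH2O on C10) and C3=C4–C15 (on C5); TBS = tert-butyldimethylsilyl, TBDPS = tert-butyldiphenylsilyl, Tr = triphenylmethyl; the five starting materials are assumed to be purchasable.

Step 1
Reactants: 1 4-methyl hydrogen itaconate (2-methylidenebutanedioic acid 4-methyl ester)
Product: 3 methyl 3-(hydroxymethyl)but-3-enoate, via mixed carbonic anhydride 2 (not isolated)
Conditions: i-BuOCOCl, N-methylmorpholine, THF, −15 °C; then NaBH4, H2O, 0 °C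
Reagents that add atoms: none
Why: Mixed-anhydride activation and NaBH4 reduction should reduce only the free conjugated carboxyl to the allylic alcohol (future C15), because the methyl ester is inert to NaBH4 at 0 °C.

Step 2
Reactants: 3 methyl 3-(hydroxymethyl)but-3-enoate
Product: 4 methyl 3-[(tert-butyldiphenylsilyloxy)methyl]but-3-enoate
Conditions: TBDPSCl, imidazole, CH2Cl2, 0 → 25 °C
Reagents that add atoms: tert-butyl(chloro)diphenylsilane, CC(C)(C)[Si](Cl)(c1ccccc1)c1ccccc1
Why: Imidazole-promoted silylation of the primary alcohol installs a silyl ether that should survive every later acidic, basic and reductive step.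

Step 3
Reactants: 4 methyl 3-[(tert-butyldiphenylsilyloxy)methyl]but-3-enoate
Product: 5 3-[(tert-butyldiphenylsilyloxy)methyl]but-3-enoic acid
Conditions: LiOH, THF–H2O, 0 °C; then 1 M HCl to pH 4
Reagents that add atoms: lithium hydroxide, [Li+].[OH-]
Why: Cold saponification of the unhindered methyl ester should give the β,γ-unsaturated acid without moving the 1,1-disubstituted alkene into conjugation.

Step 4
Reactants: 6 (E)-but-2-enal
Product: 8 (Z)-2-bromobut-2-enal, via 2,3-dibromobutanal 7 (not isolated)
Conditions: Br2, CH2Cl2, 0 °C; then Et3N, 0 → 25 °C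
Reagents that add atoms: bromine, BrBr
Why: Bromine addition followed by amine-induced E1cB loss of HBr should give the α-bromo enal in its preferred Z form (Br cis to methyl), which fixes the geometry of the side-chain acid.

Step 5
Reactants: 8 (Z)-2-bromobut-2-enal
Product: 9 (Z)-2-bromobut-2-en-1-ol
Conditions: NaBH4, CeCl3·7H2O, MeOH, 0 °C
Reagents that add atoms: none
Why: Luche reduction should give clean 1,2-reduction of the enal and leave the vinyl bromide and the alkene geometry untouched.

Step 6
Reactants: 9 (Z)-2-bromobut-2-en-1-ol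
Product: 10 (Z)-(2-bromobut-2-enyloxy)(tert-butyl)diphenylsilane
Conditions: TBDPSCl, imidazole, CH2Cl2, 0 → 25 °C
Reagents that add atoms: tert-butyl(chloro)diphenylsilane, CC(C)(C)[Si](Cl)(c1ccccc1)c1ccccc1
Why: Standard silylation protects the allylic alcohol before the halogen–metal exchange.

Step 7
Reactants: 10 (Z)-(2-bromobut-2-enyloxy)(tert-butyl)diphenylsilane
Product: 12 (Z)-2-[(tert-butyldiphenylsilyloxy)methyl]but-2-enoic acid, via alkenyllithium 11 (not isolated)
Conditions: t-BuLi (2.1 equiv), Et2O, −78 °C; CO2 (gas), −78 → 0 °C; then 1 M HCl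
Reagents that add atoms: carbon dioxide, O=C=O
Why: Bromine–lithium exchange proceeds with retention at the configurationally stable alkenyllithium, so carboxylation should place CO2H cis to the methyl group.

Step 8
Reactants: 13 (S)-5-(trityloxymethyl)dihydrofuran-2(3H)-one; 14 (tert-butyldimethylsilyloxy)acetaldehyde
Product: 17 (S,E)-3-[2-(tert-butyldimethylsilyloxy)ethylidene]-5-(trityloxymethyl)dihydrofuran-2(3H)-one, via aldol adduct 15 (not isolated), via mesylate 16 (not isolated)
Conditions: LiN(i-Pr)2, THF, −78 °C; 14; MsCl, −78 → 0 °C; then DBU, 0 → 25 °C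
Reagents that add atoms: none
Why: Aldol addition of the lactone enolate, mesylation of the aldolate and E1cB elimination (aldol condensation) should give the E alkylidene lactone, with the CH2OTBS arm cis to the ring CH2.

Step 9
Reactants: 17 the TBS-protected alkylidene lactone
Product: 18 (S,E)-3-(2-hydroxyethylidene)-5-(trityloxymethyl)dihydrofuran-2(3H)-one
Conditions: TBAF, AcOH, THF, 0 → 25 °C
Reagents that add atoms: none
Why: Buffered fluoride cleaves only the primary TBS ether, and the E geometry keeps the new hydroxyl away from the lactone carbonyl so that no translactonisation can occur.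

Step 10
Reactants: 18 the allylic alcohol; 5 3-[(tert-butyldiphenylsilyloxy)methyl]but-3-enoic acid
Product: 19 the allylic ester of 18 with acid 5
Conditions: EDC·HCl, DMAP (cat.), CH2Cl2, 0 °C
Reagents that add atoms: none
Why: Carbodiimide (Steglich-type) esterification at 0 °C joins the two fragments under conditions that should keep the β,γ-alkene of 5 out of conjugation.

Step 11
Reactants: 19 the allylic ester
Product: 22 (2S)-2-[(3R,5S)-2-oxo-5-(trityloxymethyl)-3-vinyltetrahydrofuran-3-yl]-3-[(tert-butyldiphenylsilyloxy)methyl]but-3-enoic acid, via silyl ketene acetal 20 (not isolated), via trimethylsilyl ester 21 (not isolated)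
Conditions: LiN(SiMe3)2, Me3SiCl, Et3N, THF–DMPU, −78 → 50 °C; then 1 M HCl
Reagents that add atoms: none
Why: In the Ireland–Claisen rearrangement the (Z)-silyl ketene acetal (C4 unit cis to OSiMe3, favoured by DMPU) should react through a chair transition state on the face of the E alkylidene lactone anti to CH2OTr, forming C5–C10, setting quaternary C10 (R) and C5 (S) relative to C8 and unveiling the C10 vinyl group.

Step 12
Reactants: 22 the Claisen acid
Product: 24 γ-lactone (C6 carbonyl and C14–O in the ring) with a free C8 hydroxyl (5S,8S,10R), via dihydroxy acid 23 (not isolated)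
Conditions: LiBH4 (3 equiv), THF, 0 → 25 °C; then 0.5 M HCl to pH 3–4, 25 °C
Reagents that add atoms: none
Why: LiBH4 reduces the lactone but not the lithium carboxylate formed in situ, and on acidification the new primary C14 hydroxyl closes the γ-lactone onto C6 (5-exo-trig, Thorpe–Ingold assisted), which differentiates C6 from C14 and frees the C8 hydroxyl.

Step 13
Reactants: 24 the hydroxy lactone
Product: 25 its C8 tert-butyldimethylsilyl ether
Conditions: TBSOTf, 2,6-lutidine, CH2Cl2, −78 → 0 °C
Reagents that add atoms: tert-butyldimethylsilyl trifluoromethanesulfonate, CC(C)(C)[Si](C)(C)OS(=O)(=O)C(F)(F)F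
Why: The silyl triflate silylates the hindered secondary alcohol quickly under buffered conditions that leave the trityl ether intact.

Step 14
Reactants: 25 the silylated lactone
Product: 27 methyl acetal of the C6 lactol with a free C7 hydroxyl (both anomers), via lactol 26 (not isolated)
Conditions: i-Bu2AlH (1.2 equiv), CH2Cl2, −78 °C; aq. KNaC4H4O6 work-up; crude lactol then CSA (cat.), MeOH–CH2Cl2, 0 → 25 °C
Reagents that add atoms: methanol, CO
Why: Low-temperature i-Bu2AlH reduction stops at the lactol, and acidic methanol then forms the methyl acetal (masked C6 aldehyde) while removing the trityl group by SN1 methanolysis, the secondary TBS and the TBDPS ethers being stable to these conditions.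

Step 15
Reactants: 27 the acetal alcohol
Product: 28 the C7 aldehyde (α-silyloxy aldehyde)
Conditions: Dess–Martin periodinane, NaHCO3, CH2Cl2, 0 → 25 °C
Reagents that add atoms: none
Why: Buffered Dess–Martin oxidation gives the α-silyloxy aldehyde without epimerisation at C8 and without touching the acetal.

Step 16
Reactants: 28 the C7 aldehyde; 29 methyl acrylate
Product: 30 Morita–Baylis–Hillman adduct (C7 carbinol, both epimers)
Conditions: DABCO (1 equiv), methyl acrylate (10 equiv), MeOH (2 equiv), 25 °C
Reagents that add atoms: none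
Why: In the Morita–Baylis–Hillman reaction the α-oxygenated aldehyde is an activated acceptor, and the configuration of the new carbinol does not matter because it is erased in the next step.

Step 17
Reactants: 30 the Morita–Baylis–Hillman adduct
Product: 31 methyl (Z)-2-(bromomethyl)alk-2-enoate (C7=C11, C13 bromide), C6 still as methyl acetal
Conditions: NBS, Me2S, CH2Cl2, 0 → 25 °C
Reagents that add atoms: N-bromosuccinimide, O=C1CCC(=O)N1Br
Why: The bromosulfonium salt formed in situ activates the allylic alcohol and bromide attacks the methylene terminus (SN2′, Corey–Kim-type conditions), which should give the primary allylic bromide with C8 trans to the ester.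

Step 18
Reactants: 31 the bromide acetal
Product: 32 the C6 lactol bearing the (Z)-2-(bromomethyl)enoate
Conditions: AcOH–THF–H2O (3:1:1), 35 °C
Reagents that add atoms: water, O
Why: Mild aqueous acid should hydrolyse the 2-methoxytetrahydrofuran acetal much faster than it cleaves the silyl ethers or solvolyses the allylic bromide.

Step 19
Reactants: 32 the lactol bromide
Product: 35 trans-fused α-methylene lactone (8-OTBS 15-OTBDPS free 14-OH), via allylchromium dichloride 33 (not isolated), via hydroxy ester 34 (not isolated)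
Conditions: CrCl2 (6 equiv), DMF, 25 °C; aq. NH4Cl; then PPTS (cat.), CH2Cl2, 25 °C
Reagents that add atoms: none
Why: Two equivalents of CrCl2 (divalent chromium, one electron each) reduce the allylic C–Br bond to a weakly basic σ-allyl species of trivalent chromium that tolerates the hydroxyl group, while the lactol opens under the Lewis-acidic chromium salts to the C6 aldehyde; the γ-carbon C7 then adds to C6 with allylic transposition through a six-membered Zimmerman–Traxler array, which generates the C11=C13 methylene, and the C6 alkoxide acylates on the methyl ester. The closest known reaction type is the chromium-mediated intramolecular Nozaki–Hiyama–Kishi (Barbier-type) 2-(alkoxycarbonyl)allylation of formyl-tethered 2-(bromomethyl)alk-2-enoates, which is known to fuse α-methylene-γ-butyrolactones trans onto six-membered rings. The cyclohexane closes by 6-exo-trig attack of C7 on the aldehyde carbon and the lactone by 5-exo-trig acyl substitution of O6 at C12. C6 (R) and C7 (geometry of the target) are set together by a chair–chair, trans-decalin-like transition state in which C5, C8 and C10 hold their large groups equatorial and the new C6–O and C7–C11 bonds are both equatorial, hence trans. The step needs anti selectivity and γ-regioselectivity: allylchromium species equilibrate their alkene geometry by σ–π–σ shifts, so the Z bromide can react through the E allylmetal (Curtin–Hammett), whereas the array with an axial C6–O bond would clash 1,3-diaxially with the axial CH2OH group on C10. DMF as donor solvent should suppress chelation by the free C14 hydroxyl, and the silyloxy group at C8 is too poor a leaving group for 1,4-elimination of the allylmetal.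

Step 20
Reactants: 35 the lactone with free C14 hydroxyl
Product: 36 its C14 tert-butyldiphenylsilyl ether
Conditions: TBDPSCl, imidazole, DMAP (cat.), DMF, 25 °C
Reagents that add atoms: tert-butyl(chloro)diphenylsilane, CC(C)(C)[Si](Cl)(c1ccccc1)c1ccccc1
Why: The neopentyl primary hydroxyl is the only free hydroxyl, so silylation should be unambiguous and protects C14 before the acylation.

Step 21
Reactants: 36 the fully silylated lactone
Product: 37 the C8 alcohol (C14 and C15 still as TBDPS ethers)
Conditions: HF·pyridine, pyridine, THF, 0 → 25 °C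
Reagents that add atoms: none
Why: Buffered HF·pyridine should remove the secondary TBS ether far faster than the two primary TBDPS ethers, exposing only the C8 hydroxyl.

Step 22
Reactants: 37 the C8 alcohol; 12 (Z)-2-[(tert-butyldiphenylsilyloxy)methyl]but-2-enoic acid
Product: 39 the tris-TBDPS ether of the target, via mixed anhydride 38 (not isolated)
Conditions: 2,4,6-Cl3C6H2COCl, Et3N, toluene, 25 °C; then 37, toluene, 75 °C (no DMAP)
Reagents that add atoms: none
Why: Yamaguchi-type esterification through the mixed trichlorobenzoic anhydride is run without a nucleophilic amine catalyst, so that no reversible conjugate addition can isomerise the Z alkene, and the alcohol attacks the less hindered aliphatic carbonyl.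

Step 23
Reactants: 39 the tris-TBDPS ether
Product: 40 the target
Conditions: HF·pyridine, pyridine, THF, 25 → 40 °C
Reagents that add atoms: none
Why: Fluoride-mediated cleavage of the three TBDPS ethers under non-basic conditions should leave the α-methylene lactone and the allylic ester untouched.

Compound list
1 | 4-methyl hydrogen itaconate | COC(=O)CC(=C)C(=O)O | starting material
2 | isobutyl carbonic mixed anhydride of 1 | COC(=O)CC(=C)C(=O)OC(=O)OCC(C)C | intermediate (not isolated)
3 | methyl 3-(hydroxymethyl)but-3-enoate | COC(=O)CC(=C)CO | intermediate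
4 | methyl 3-[(tert-butyldiphenylsilyloxy)methyl]but-3-enoate | COC(=O)CC(=C)CO[Si](c1ccccc1)(c1ccccc1)C(C)(C)C | intermediate
5 | 3-[(tert-butyldiphenylsilyloxy)methyl]but-3-enoic acid | OC(=O)CC(=C)CO[Si](c1ccccc1)(c1ccccc1)C(C)(C)C | intermediate
6 | (E)-but-2-enal | C/C=C/C=O | starting material
7 | 2,3-dibromobutanal | CC(Br)C(Br)C=O | intermediate (not isolated)
8 | (Z)-2-bromobut-2-enal | C/C=C(\Br)C=O | intermediate
9 | (Z)-2-bromobut-2-en-1-ol | C/C=C(\Br)CO | intermediate
10 | (Z)-(2-bromobut-2-enyloxy)(tert-butyl)diphenylsilane | C/C=C(\Br)CO[Si](c1ccccc1)(c1ccccc1)C(C)(C)C | intermediate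
11 | alkenyllithium from 10 (Li in place of Br, geometry retained) | C/C=C(\[Li])CO[Si](c1ccccc1)(c1ccccc1)C(C)(C)C | intermediate (not isolated)
12 | (Z)-2-[(tert-butyldiphenylsilyloxy)methyl]but-2-enoic acid | C/C=C(\C(=O)O)CO[Si](c1ccccc1)(c1ccccc1)C(C)(C)C | intermediate
13 | (S)-5-(trityloxymethyl)dihydrofuran-2(3H)-one | O=C1CC[C@@H](COC(c2ccccc2)(c2ccccc2)c2ccccc2)O1 | starting material
14 | (tert-butyldimethylsilyloxy)acetaldehyde | O=CCO[Si](C)(C)C(C)(C)C | starting material
15 | (5S)-3-[1-hydroxy-2-(TBS-oxy)ethyl]-5-(trityloxymethyl)dihydrofuran-2(3H)-one (mixture at the two new centres) | O=C1C(C(O)CO[Si](C)(C)C(C)(C)C)C[C@@H](COC(c2ccccc2)(c2ccccc2)c2ccccc2)O1 | intermediate (not isolated)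
16 | methanesulfonate of 15 | O=C1C(C(OS(C)(=O)=O)CO[Si](C)(C)C(C)(C)C)C[C@@H](COC(c2ccccc2)(c2ccccc2)c2ccccc2)O1 | intermediate (not isolated)
17 | (S,E)-3-[2-(TBS-oxy)ethylidene]-5-(trityloxymethyl)dihydrofuran-2(3H)-one | O=C1/C(=C/CO[Si](C)(C)C(C)(C)C)C[C@@H](COC(c2ccccc2)(c2ccccc2)c2ccccc2)O1 | intermediate
18 | (S,E)-3-(2-hydroxyethylidene)-5-(trityloxymethyl)dihydrofuran-2(3H)-one | O=C1/C(=C/CO)C[C@@H](COC(c2ccccc2)(c2ccccc2)c2ccccc2)O1 | intermediate
19 | ester of 18 with acid 5 | O=C1/C(=C/COC(=O)CC(=C)CO[Si](c2ccccc2)(c2ccccc2)C(C)(C)C)C[C@@H](COC(c2ccccc2)(c2ccccc2)c2ccccc2)O1 | intermediate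
20 | (Z)-trimethylsilyl ketene acetal of 19 (C4 unit cis to OSiMe3) | O=C1/C(=C/CO/C(O[Si](C)(C)C)=C/C(=C)CO[Si](c2ccccc2)(c2ccccc2)C(C)(C)C)C[C@@H](COC(c2ccccc2)(c2ccccc2)c2ccccc2)O1 | intermediate (not isolated)
21 | trimethylsilyl ester of 22 | C=C[C@]1(C[C@@H](COC(c2ccccc2)(c2ccccc2)c2ccccc2)OC1=O)[C@@H](C(=O)O[Si](C)(C)C)C(=C)CO[Si](c2ccccc2)(c2ccccc2)C(C)(C)C | intermediate (not isolated)
22 | (2S)-2-[(3R,5S)-2-oxo-5-(trityloxymethyl)-3-vinyltetrahydrofuran-3-yl]-3-[(TBDPS-oxy)methyl]but-3-enoic acid (5S,8S,10R) | C=C[C@]1(C[C@@H](COC(c2ccccc2)(c2ccccc2)c2ccccc2)OC1=O)[C@@H](C(=O)O)C(=C)CO[Si](c2ccccc2)(c2ccccc2)C(C)(C)C | intermediate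
23 | open-chain C8,C14-dihydroxy C6 acid (5S,8S,10R) | C=C[C@](CO)(C[C@H](O)COC(c1ccccc1)(c1ccccc1)c1ccccc1)[C@@H](C(=O)O)C(=C)CO[Si](c1ccccc1)(c1ccccc1)C(C)(C)C | intermediate (not isolated)
24 | γ-lactone C6(=O)–O–C14 with C10 vinyl, C5 silyloxymethyl-vinyl unit, free C8–OH, C7–OTr (5S,8S,10R) | C=C[C@@]1(C[C@H](O)COC(c2ccccc2)(c2ccccc2)c2ccccc2)COC(=O)[C@H]1C(=C)CO[Si](c1ccccc1)(c1ccccc1)C(C)(C)C | intermediate
25 | C8 TBS ether of 24 | C=C[C@@]1(C[C@H](O[Si](C)(C)C(C)(C)C)COC(c2ccccc2)(c2ccccc2)c2ccccc2)COC(=O)[C@H]1C(=C)CO[Si](c1ccccc1)(c1ccccc1)C(C)(C)C | intermediate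
26 | C6 lactol of 25 (both anomers) | C=C[C@@]1(C[C@H](O[Si](C)(C)C(C)(C)C)COC(c2ccccc2)(c2ccccc2)c2ccccc2)COC(O)[C@H]1C(=C)CO[Si](c1ccccc1)(c1ccccc1)C(C)(C)C | intermediate (not isolated)
27 | C6 methyl acetal with free C7–OH, C8–OTBS (5S,8S,10R; both anomers) | C=C[C@@]1(C[C@H](O[Si](C)(C)C(C)(C)C)CO)COC(OC)[C@H]1C(=C)CO[Si](c1ccccc1)(c1ccccc1)C(C)(C)C | intermediate
28 | C7 aldehyde of 27 | C=C[C@@]1(C[C@H](O[Si](C)(C)C(C)(C)C)C=O)COC(OC)[C@H]1C(=C)CO[Si](c1ccccc1)(c1ccccc1)C(C)(C)C | intermediate
29 | methyl acrylate | C=CC(=O)OC | starting material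
30 | Morita–Baylis–Hillman adduct: methyl 2-[C7 hydroxyalkyl]acrylate (C7 epimers) | C=C[C@@]1(C[C@H](O[Si](C)(C)C(C)(C)C)C(O)C(=C)C(=O)OC)COC(OC)[C@H]1C(=C)CO[Si](c1ccccc1)(c1ccccc1)C(C)(C)C | intermediate
31 | methyl (Z)-2-(bromomethyl)enoate (C8 cis to CH2Br), C6 methyl acetal | C=C[C@@]1(C[C@H](O[Si](C)(C)C(C)(C)C)/C=C(\CBr)C(=O)OC)COC(OC)[C@H]1C(=C)CO[Si](c1ccccc1)(c1ccccc1)C(C)(C)C | intermediate
32 | C6 lactol of 31 (both anomers) | C=C[C@@]1(C[C@H](O[Si](C)(C)C(C)(C)C)/C=C(\CBr)C(=O)OC)COC(O)[C@H]1C(=C)CO[Si](c1ccccc1)(c1ccccc1)C(C)(C)C | intermediate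
33 | open-chain hydroxy aldehyde carrying the σ-allylchromium dichloride (trivalent chromium) at C13 | C=C[C@](CO)(C[C@H](O[Si](C)(C)C(C)(C)C)/C=C(\C[Cr](Cl)Cl)C(=O)OC)[C@@H](C=O)C(=C)CO[Si](c1ccccc1)(c1ccccc1)C(C)(C)C | intermediate (not isolated)
34 | cyclised C6 hydroxy methyl ester (ring closed, lactone open) | C=C[C@]1(CO)C[C@H](O[Si](C)(C)C(C)(C)C)[C@@H](C(=C)C(=O)OC)[C@H](O)[C@H]1C(=C)CO[Si](c1ccccc1)(c1ccccc1)C(C)(C)C | intermediate (not isolated)
35 | trans-fused α-methylene-γ-lactone, 8-OTBS, 15-OTBDPS, free 14-OH (stereocentres as in the target) | C=C[C@]1(CO)C[C@H](O[Si](C)(C)C(C)(C)C)[C@H]2C(=C)C(=O)O[C@@H]2[C@H]1C(=C)CO[Si](c1ccccc1)(c1ccccc1)C(C)(C)C | intermediate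
36 | 14-O-TBDPS ether of 35 | C=C[C@]1(CO[Si](c3ccccc3)(c3ccccc3)C(C)(C)C)C[C@H](O[Si](C)(C)C(C)(C)C)[C@H]2C(=C)C(=O)O[C@@H]2[C@H]1C(=C)CO[Si](c1ccccc1)(c1ccccc1)C(C)(C)C | intermediate
37 | C8 alcohol, 14,15-bis-TBDPS ether | C=C[C@]1(CO[Si](c3ccccc3)(c3ccccc3)C(C)(C)C)C[C@H](O)[C@H]2C(=C)C(=O)O[C@@H]2[C@H]1C(=C)CO[Si](c1ccccc1)(c1ccccc1)C(C)(C)C | intermediate
38 | mixed anhydride of 12 with 2,4,6-trichlorobenzoic acid | C/C=C(\C(=O)OC(=O)c1c(Cl)cc(Cl)cc1Cl)CO[Si](c1ccccc1)(c1ccccc1)C(C)(C)C | intermediate (not isolated)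
39 | tris-TBDPS ether of the target | C=C[C@]1(CO[Si](c3ccccc3)(c3ccccc3)C(C)(C)C)C[C@H](OC(=O)/C(=C\C)CO[Si](c3ccccc3)(c3ccccc3)C(C)(C)C)[C@H]2C(=C)C(=O)O[C@@H]2[C@H]1C(=C)CO[Si](c1ccccc1)(c1ccccc1)C(C)(C)C | intermediate
40 | target (5S,6R,7R,8S,10R), 8-O-[(Z)-2-(hydroxymethyl)but-2-enoyl] | C=C[C@]1(CO)C[C@H](OC(=O)/C(=C\C)CO)[C@H]2C(=C)C(=O)O[C@@H]2[C@H]1C(=C)CO | target

Total step count: 23. Longest linear sequence: 17 steps (1 → 40, steps 1–3 and then 10–23).

Steps most likely to fail

Step 19 (key step). The allylchromium intermediate may be protonated by the lactol or primary hydroxyl before C–C bond formation, the lactol may open too slowly, or chelation by the free C14 hydroxyl may erode the facial selectivity at C6/C7. The fallback replaces the organometallic addition by a radical cyclisation; it sets out from 30 and returns at 35. Compound 30 would be acetylated (Ac2O, DMAP, CH2Cl2) to the secondary allylic acetate F1. DABCO (THF, 60 °C) would transpose this to the primary (E)-2-(acetoxymethyl)enoate F2, and AcOH–THF–H2O would unmask the lactol F3. SmI2 (THF–MeOH, −78 → 0 °C) would then reduce the open aldehyde to its ketyl radical, which adds 6-exo to C7 of the enoate anti to the samarium alkoxide. The resulting samarium enolate expels acetate to form the exocyclic methylene, and lactonisation gives 35.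

Step 11. Base may attack the alkylidene lactone by γ-deprotonation or conjugate addition, and imperfect control of ketene acetal geometry or of the face of attack would erode the C5/C10 configuration. The fallback builds the two centres stepwise by polar chemistry; it sets out from 13 and returns at 25. Compound 13 would be condensed with acetaldehyde (LiN(i-Pr)2; MeCHO; MsCl; DBU) to the ethylidene lactone F4. γ-Deprotonation (LiN(i-Pr)2, THF–DMPU, −78 °C) and α-alkylation of the dienolate with tert-butyl bromoacetate anti to CH2OTr would give the α-vinyl lactone F5, with quaternary C10 set by the ring. LiBH4 would reduce the lactone to the diol ester F6, which KOt-Bu (cat.) would relactonise to the hydroxy lactone F7, and TBSOTf would give the silyl ether F8. Pd-catalysed α-alkenylation of its lithium enolate (LiN(SiMe3)2, Pd(dba)2, P(t-Bu)3, toluene) with the 2-bromoallyl silyl ether F9 (from 2-bromoprop-2-en-1-ol and TBDPSCl), followed by base equilibration at C5 to the isomer with the new group anti to the larger C9 arm, would give 25.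

Step 16. Addition to the hindered α-silyloxy aldehyde may be very slow, with gradual epimerisation at C8 under prolonged amine exposure. The fallback avoids the amine catalyst; it sets out from 28 and returns at 30. 1,4-Hydroalumination of methyl propiolate with i-Bu2AlH–HMPA (THF, 0 °C) gives the α-aluminoacrylate, which would add to 28 within hours to give 30 directly, so no new compound is made (F0).

Further compounds
F1 | step 19 | acetate of 30 at the C7 carbinol | C=C[C@@]1(C[C@H](O[Si](C)(C)C(C)(C)C)C(OC(C)=O)C(=C)C(=O)OC)COC(OC)[C@H]1C(=C)CO[Si](c1ccccc1)(c1ccccc1)C(C)(C)C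
F2 | step 19 | methyl (E)-2-(acetoxymethyl)enoate (C8 cis to CH2OAc), C6 methyl acetal | C=C[C@@]1(C[C@H](O[Si](C)(C)C(C)(C)C)/C=C(\COC(C)=O)C(=O)OC)COC(OC)[C@H]1C(=C)CO[Si](c1ccccc1)(c1ccccc1)C(C)(C)C
F3 | step 19 | C6 lactol of F2 | C=C[C@@]1(C[C@H](O[Si](C)(C)C(C)(C)C)/C=C(\COC(C)=O)C(=O)OC)COC(O)[C@H]1C(=C)CO[Si](c1ccccc1)(c1ccccc1)C(C)(C)C
F4 | step 11 | (S,E)-3-ethylidene-5-(trityloxymethyl)dihydrofuran-2(3H)-one | O=C1/C(=C/C)C[C@@H](COC(c2ccccc2)(c2ccccc2)c2ccccc2)O1
F5 | step 11 | tert-butyl 2-[(5S)-2-oxo-5-(trityloxymethyl)-3-vinyltetrahydrofuran-3-yl]acetate (CH2CO2t-Bu trans to CH2OTr) | C=C[C@@]1(CC(=O)OC(C)(C)C)C[C@@H](COC(c2ccccc2)(c2ccccc2)c2ccccc2)OC1=O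
F6 | step 11 | tert-butyl 3-(hydroxymethyl)-3-vinyl-5-hydroxy-6-(trityloxy)hexanoate (diol ester from F5) | C=C[C@](CO)(C[C@H](O)COC(c1ccccc1)(c1ccccc1)c1ccccc1)CC(=O)OC(C)(C)C
F7 | step 11 | γ-lactone C6(=O)–O–C14 lacking the C5 substituent, free C8–OH | C=C[C@@]1(C[C@H](O)COC(c2ccccc2)(c2ccccc2)c2ccccc2)COC(=O)C1
F8 | step 11 | C8 TBS ether of F7 | C=C[C@@]1(C[C@H](O[Si](C)(C)C(C)(C)C)COC(c2ccccc2)(c2ccccc2)c2ccccc2)COC(=O)C1
F9 | step 11 | (2-bromoprop-2-enyloxy)(tert-butyl)diphenylsilane | C=C(Br)CO[Si](c1ccccc1)(c1ccccc1)C(C)(C)C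
F0 | step 16 | none | none
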